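**Retrosynthetic overview**
1. Target 35 ⇐ 9α‑alcohol 31 (senecioylation, then release of C2) ⇐ C9 ketone 29 (hydride from the convex face) ⇐ C8 ketone 25 (C7 isopropenyl by α‑iodination, Suzuki coupling and conjugate reduction; C9–O by enolate hydroxylation) ⇐ cis‑fused enedione 16.
2. Feature used: the C2 ketone and the C8 oxygen are 1,5‑related through C1–C10–C9, so C1–C10 is a Michael bond; cutting it opens ring A and leaves ring B as the prochiral 4‑methyl‑4‑alkylcyclohexa‑2,5‑dienone 15, in which only C4 is stereogenic.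
3. 15 ⇐ Robinson annulation of aldehyde 7 with methyl vinyl ketone and Saegusa–Ito dehydrogenation; 7 ⇐ hydroboration/oxidation of 3 ⇐ Rh‑catalysed asymmetric isopropenyl addition to (E)‑pent‑3‑en‑2‑one (sets C4).
4. Ring order: ring B first (as the dienone), ring A second by the amine‑catalysed desymmetrising Michael closure, which fixes C5 and C10 together.

Key step: step 8

Remarks
- Eremophilane numbering is used for the bicyclic compounds: ring A = C1–C5, C10 (C2 carbonyl, C4 and C5 methyls); ring B = C5–C10. β is the face of the C5 methyl group. 4‑Me, 5‑Me and 10‑H are β throughout. The target is 7β‑isopropenyl, 8α‑OAc, 9α‑O‑senecioyl, i.e. (4S,5R,7R,8R,9S,10S).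
- Assumption (step 1): the usual BINAP–Rh facial model for (E)‑enones predicts the (S)‑ketone from (R)‑BINAP; if the opposite sense is found, (S)‑BINAP is used.
- Assumption (step 8): 9‑amino‑9‑deoxy‑epi‑quinidine is taken as the catalyst matched with (S)‑C4; if arm selection is the opposite, the quinine‑derived pseudoenantiomer is used.
- The 9α‑oxygen of the target lies in the concave pocket under ring A, next to C2. A C2 ketal puts an axial oxygen into that pocket. The ketal is therefore exchanged for a planar hydrazone before C9 is inverted (steps 17–20).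

**Step 1**
Reactants: 1 (E)‑pent‑3‑en‑2‑one; 2 isopropenylboronic acid pinacol ester
Product: 3 (S)‑4,5‑dimethylhex‑5‑en‑2‑one
Conditions: Rh(acac)(C2H4)2 (3 mol %), (R)‑BINAP, KOH (aq., cat.), dioxane–H2O, 80 °C
Reagents that add atoms: none
Why: Hayashi–Miyaura Rh‑catalysed asymmetric 1,4‑addition of the alkenylboron reagent, in which the BINAP–Rh–alkenyl species adds to one enantioface of the (E)‑enone and so sets C4.

**Step 2**
Reactants: 3 (S)‑4,5‑dimethylhex‑5‑en‑2‑one
Product: 4 2‑[(2S)‑2,3‑dimethylbut‑3‑en‑1‑yl]‑2‑methyl‑1,3‑dioxolane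
Conditions: HOCH2CH2OH, PPTS (cat.), benzene, reflux, Dean–Stark
Reagents that add atoms: ethylene glycol, OCCO
Why: Acid‑catalysed ketalisation with azeotropic removal of water masks the methyl ketone against borane and base, and PPTS is mild enough to leave the 1,1‑disubstituted alkene in place.

**Step 3**
Reactants: 4 ketal alkene
Product: 6 (3S)‑2,3‑dimethyl‑4‑(2‑methyl‑1,3‑dioxolan‑2‑yl)butan‑1‑ol (C2 epimers), via alkylborane 5 (not isolated)
Conditions: 9‑BBN, THF, 0 °C → rt; then NaOH (aq.), H2O2, 0 °C → rt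
Reagents that add atoms: hydrogen peroxide, OO
Why: Anti‑Markovnikov hydroboration–oxidation of the 1,1‑disubstituted alkene gives the primary alcohol; the new centre (future C5) forms as a mixture, which is immaterial because it becomes the symmetric quaternary carbon.

**Step 4**
Reactants: 6 primary alcohol
Product: 7 (3S)‑2,3‑dimethyl‑4‑(2‑methyl‑1,3‑dioxolan‑2‑yl)butanal (C2 epimers)
Conditions: Dess–Martin periodinane, NaHCO3, CH2Cl2, rt
Reagents that add atoms: none
Why: Buffered Dess–Martin oxidation converts the primary alcohol into the aldehyde without touching the ketal.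

**Step 5**
Reactants: 7 aldehyde; 8 methyl vinyl ketone
Product: 11 4‑methyl‑4‑[(2S)‑1‑(2‑methyl‑1,3‑dioxolan‑2‑yl)propan‑2‑yl]cyclohex‑2‑en‑1‑one (ring C4 epimers), via Michael adduct 9 (not isolated), via aldol 10 (not isolated)
Conditions: KOH (0.2 equiv), EtOH, 0 °C → rt; then 70 °C
Reagents that add atoms: none
Why: Robinson annulation, in which Michael addition of the α‑branched aldehyde enolate to the enone creates the quaternary carbon and aldol condensation of the methyl ketone onto the now non‑enolisable aldehyde closes the cyclohexenone; the ring stereocentre is erased in step 6.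

**Step 6**
Reactants: 11 cyclohexenone
Product: 14 4‑methyl‑4‑[(2S)‑1‑(2‑methyl‑1,3‑dioxolan‑2‑yl)propan‑2‑yl]cyclohexa‑2,5‑dien‑1‑one, via lithium dienolate 12 (not isolated), via silyl dienol ether 13 (not isolated)
Conditions: LiN(iPr)2, THF, −78 °C; Me3SiCl; then Pd(OAc)2 (1.05 equiv), MeCN, rt
Reagents that add atoms: none
Why: Saegusa–Ito oxidation, in which kinetic α′‑deprotonation (the γ‑carbon is quaternary) gives the cross‑conjugated silyl dienol ether and Pd(OAc)2 effects dehydrosilylation to the dienone.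

**Step 7**
Reactants: 14 dienone ketal
Product: 15 4‑methyl‑4‑[(2S)‑4‑oxopentan‑2‑yl]cyclohexa‑2,5‑dien‑1‑one
Conditions: 1 M aq. HCl, THF, 0 °C → rt (short)
Reagents that add atoms: water, O
Why: Mild aqueous acid hydrolysis of the dioxolane frees the methyl ketone, and the low temperature and short contact should prevent acid‑promoted background cyclisation.

**Step 8**
Reactants: 15 dienone methyl ketone
Product: 16 (4S,4aR,8aR)‑4,4a‑dimethyl‑3,4,4a,8a‑tetrahydronaphthalene‑2,7(1H,8H)‑dione (cis‑fused; C2 and C8 ketones, C6=C7)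
Conditions: 9‑amino‑9‑deoxy‑epi‑quinidine (20 mol %), PhCO2H (40 mol %), toluene, 40 °C
Reagents that add atoms: none
Why: The primary amine condenses with the methyl ketone to an iminium ion that tautomerises to the less substituted enamine, whose terminal carbon C1 adds to C10, the β‑carbon of one enone arm, and hydrolysis of the product iminium ion returns the catalyst. The closest known reaction type is the amine‑catalysed desymmetrising intramolecular Michael addition of carbonyl‑tethered 4,4‑disubstituted cyclohexadienones. Ring A closes in a 6‑(enolendo)‑exo‑trig mode, whereas the enamine through C3 could only give a four‑membered ring and is unproductive. C10 is set by the tether, which reaches the dienone only on the face that carries C4 and so gives the cis fusion; C5 is set by the choice of arm, governed by the catalyst together with a chair‑like transition state that keeps the C4 methyl equatorial. The step needs arm selectivity, supplied by the catalyst matched to C4; since the same catalyst should steer the minor (R)‑C4 enantiomer of 15 to a separable diastereomer, the closure should also raise the enantiomeric purity of 16. The untouched arm C6=C7–C8=O remains as the handle for C7, C8 and C9.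

**Step 9**
Reactants: 16 enedione
Product: 17 C2 ethylene ketal of 16 (enone C6=C7–C8=O retained)
Conditions: Me3SiOCH2CH2OSiMe3, Me3SiOTf (cat.), CH2Cl2, −78 °C
Reagents that add atoms: 1,2‑bis(trimethylsilyloxy)ethane, C[Si](C)(C)OCCO[Si](C)(C)C
Why: Noyori ketalisation is selective for the saturated C2 ketone over the conjugated C8 ketone and blocks C1/C3 enolisation, C2 reduction and retro‑Michael opening of ring A.

**Step 10**
Reactants: 17 ketal enone
Product: 19 9β‑hydroxy enone, via sodium dienolate 18 (not isolated)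
Conditions: NaN(SiMe3)2, THF, −78 °C; then 2‑(phenylsulfonyl)‑3‑phenyloxaziridine, −78 °C; aq. NH4Cl
Reagents that add atoms: 2‑(phenylsulfonyl)‑3‑phenyloxaziridine, O=S(=O)(c1ccccc1)N1OC1c1ccccc1
Why: The enone can enolise only towards C9 (C5 is quaternary), and Davis oxidation of the cross‑conjugated dienolate should deliver oxygen on the convex β face, anti to C1 at C10; this C9 configuration is provisional and is reset in steps 18–20.

**Step 11**
Reactants: 19 9β‑hydroxy enone
Product: 20 9β‑(tert‑butyldimethylsilyloxy) enone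
Conditions: TBSCl, imidazole, DMF, 40 °C
Reagents that add atoms: tert‑butyldimethylsilyl chloride, CC(C)(C)[Si](C)(C)Cl
Why: Standard silylation of the secondary α‑hydroxy ketone protects C9–OH through the coupling and reduction steps.

**Step 12**
Reactants: 20 silyloxy enone
Product: 21 7‑iodo enone
Conditions: I2, pyridine–CH2Cl2 (1:1), rt
Reagents that add atoms: iodine, II
Why: Johnson α‑iodination of the enone (pyridine conjugate addition, iodination, elimination) is precedented for cyclohexenones with a quaternary γ‑carbon.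

**Step 13**
Reactants: 21 7‑iodo enone; 2 isopropenylboronic acid pinacol ester
Product: 22 7‑(prop‑1‑en‑2‑yl)‑6‑en‑8‑one
Conditions: Pd(dppf)Cl2·CH2Cl2 (5 mol %), K3PO4, dioxane–H2O (9:1), 60 °C
Reagents that add atoms: none
Why: Suzuki–Miyaura coupling of an α‑iodoenone with an alkenylboronate installs the C7 isopropenyl group.

**Step 14**
Reactants: 22 isopropenyl enone
Product: 25 7β‑isopropenyl‑8‑oxo‑9β‑silyloxy ketal, via copper enolate 23 (not isolated), via 7α‑isopropenyl ketone 24 (not isolated)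
Conditions: [(Ph3P)CuH]6 (0.4 equiv), toluene, H2O (3 equiv), rt; then DBU (0.2 equiv), CH2Cl2, rt, stopped once the C7 epimers have converged
Reagents that add atoms: none
Why: Copper hydride conjugate reduction delivers hydride to C6 and water protonates the copper dienolate at C7 (α‑protonation, no conjugation), after which brief amine‑base equilibration through the enol converts the 7α epimer into the 7β epimer, in which the C7 and C9 substituents are both equatorial on the ring B chair.

**Step 15**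
Reactants: 25 C8 ketone
Product: 26 8α‑alcohol
Conditions: NaBH4, CeCl3·7H2O, MeOH, −78 °C
Reagents that add atoms: none
Why: Luche‑type borohydride reduction by axial attack on C8 from the open β face, between the two equatorial neighbours, should give the equatorial 8α‑alcohol.

**Step 16**
Reactants: 26 8α‑alcohol
Product: 27 8α‑acetate
Conditions: Ac2O, pyridine, DMAP (cat.), CH2Cl2, rt
Reagents that add atoms: acetic anhydride, CC(=O)OC(C)=O
Why: DMAP‑catalysed acetylation installs the final C8 ester on the equatorial hydroxyl, where it is also thermodynamically preferred over O9.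

**Step 17**
Reactants: 27 acetate silyl ether ketal
Product: 28 8α‑acetoxy‑9β‑hydroxy‑7β‑isopropenyl 2‑ketone
Conditions: 48% aq. HF, MeCN, 0 °C → rt; then 1 M aq. HCl, rt
Reagents that add atoms: water, O
Why: Aqueous acid removes the silyl ether and hydrolyses the dioxolane in one operation; the ketal must go before C9 is inverted because its axial oxygen fills the concave pocket that the 9α‑oxygen has to enter.

**Step 18**
Reactants: 28 hydroxy ketone
Product: 29 8α‑acetoxy‑7β‑isopropenyl 2,9‑dione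
Conditions: Dess–Martin periodinane, NaHCO3, CH2Cl2, 0 °C → rt
Reagents that add atoms: none
Why: Buffered Dess–Martin oxidation gives the α‑acetoxy ketone under non‑enolising conditions, and C8 (equatorial acetate) and C10 (cis fusion held by the 7β substituent) are already in their preferred configurations.

**Step 19**
Reactants: 29 2,9‑dione
Product: 30 C2 N,N‑dimethylhydrazone of 29
Conditions: Me2NNH2, AcOH (cat.), EtOH, rt
Reagents that add atoms: 1,1‑dimethylhydrazine, CN(C)N
Why: Hydrazone formation should be selective for the unhindered C2 ketone over the C9 ketone flanked by two methine carbons, and the planar C=N protects C2 without placing anything in the concave pocket.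

**Step 20**
Reactants: 30 hydrazone ketone
Product: 31 8α‑acetoxy‑9α‑hydroxy C2 hydrazone
Conditions: NaBH4, MeOH–CH2Cl2 (1:1), −40 °C → 0 °C
Reagents that add atoms: none
Why: Borohydride can reach C9 only from the convex β face because the α face is buried under ring A, so the axial 9α‑alcohol cis to the 8α‑acetate should form, as in hydride reductions of hindered cis‑decalones and 5β‑steroid ketones; hydrazone and acetate are inert under these conditions.

**Step 21**
Reactants: 31 9α‑alcohol; 32 3‑methylbut‑2‑enoic acid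
Product: 34 9α‑(3‑methylbut‑2‑enoyloxy)‑8α‑acetoxy C2 hydrazone, via mixed anhydride 33 (not isolated)
Conditions: 32, 2,4,6‑trichlorobenzoyl chloride, Et3N, THF, rt; then 31, DMAP, toluene, 40 °C
Reagents that add atoms: none
Why: Yamaguchi esterification through the mixed anhydride acylates the hindered axial alcohol and avoids the acid chloride/vinylketene pathway that deconjugates senecioates.

**Step 22**
Reactants: 34 diester hydrazone
Product: 35 target
Conditions: sat. aq. oxalic acid, Et2O, rt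
Reagents that add atoms: water, O
Why: Biphasic oxalic acid hydrolysis of the N,N‑dimethylhydrazone regenerates the C2 ketone without affecting the two esters or the isopropenyl group.

**Compound list**
1 | (E)‑pent‑3‑en‑2‑one | C/C=C/C(C)=O | starting material
2 | 4,4,5,5‑tetramethyl‑2‑(prop‑1‑en‑2‑yl)‑1,3,2‑dioxaborolane | CC(=C)B1OC(C)(C)C(C)(C)O1 | starting material
3 | (S)‑4,5‑dimethylhex‑5‑en‑2‑one | CC(=O)C[C@H](C)C(C)=C | intermediate
4 | 2‑[(2S)‑2,3‑dimethylbut‑3‑en‑1‑yl]‑2‑methyl‑1,3‑dioxolane | CC1(OCCO1)C[C@H](C)C(C)=C | intermediate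
5 | 9‑[(3S)‑2,3‑dimethyl‑4‑(2‑methyl‑1,3‑dioxolan‑2‑yl)butyl]‑9‑borabicyclo[3.3.1]nonane | CC1(OCCO1)C[C@H](C)C(C)CB2C3CCCC2CCC3 | intermediate (not isolated)
6 | (3S)‑2,3‑dimethyl‑4‑(2‑methyl‑1,3‑dioxolan‑2‑yl)butan‑1‑ol (C2 epimers) | CC1(OCCO1)C[C@H](C)C(C)CO | intermediate
7 | (3S)‑2,3‑dimethyl‑4‑(2‑methyl‑1,3‑dioxolan‑2‑yl)butanal (C2 epimers) | CC1(OCCO1)C[C@H](C)C(C)C=O | intermediate
8 | but‑3‑en‑2‑one | C=CC(C)=O | starting material
9 | (3S)‑2,3‑dimethyl‑4‑(2‑methyl‑1,3‑dioxolan‑2‑yl)‑2‑(3‑oxobutyl)butanal | CC1(OCCO1)C[C@H](C)C(C)(C=O)CCC(C)=O | intermediate (not isolated)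
10 | 3‑hydroxy‑4‑methyl‑4‑[(2S)‑1‑(2‑methyl‑1,3‑dioxolan‑2‑yl)propan‑2‑yl]cyclohexan‑1‑one | CC1(OCCO1)C[C@H](C)C2(C)CCC(=O)CC2O | intermediate (not isolated)
11 | 4‑methyl‑4‑[(2S)‑1‑(2‑methyl‑1,3‑dioxolan‑2‑yl)propan‑2‑yl]cyclohex‑2‑en‑1‑one (ring C4 epimers) | CC1(OCCO1)C[C@H](C)C2(C)CCC(=O)C=C2 | intermediate
12 | lithium 4‑methyl‑4‑[(2S)‑1‑(2‑methyl‑1,3‑dioxolan‑2‑yl)propan‑2‑yl]cyclohexa‑1,5‑dien‑1‑olate | CC1(OCCO1)C[C@H](C)C2(C)CC=C([O-])C=C2.[Li+] | intermediate (not isolated)
13 | trimethylsilyl dienol ether of 11 (1‑silyloxycyclohexa‑1,5‑diene) | CC1(OCCO1)C[C@H](C)C2(C)CC=C(O[Si](C)(C)C)C=C2 | intermediate (not isolated)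
14 | 4‑methyl‑4‑[(2S)‑1‑(2‑methyl‑1,3‑dioxolan‑2‑yl)propan‑2‑yl]cyclohexa‑2,5‑dien‑1‑one | CC1(OCCO1)C[C@H](C)C2(C)C=CC(=O)C=C2 | intermediate
15 | 4‑methyl‑4‑[(2S)‑4‑oxopentan‑2‑yl]cyclohexa‑2,5‑dien‑1‑one | CC(=O)C[C@H](C)C1(C)C=CC(=O)C=C1 | intermediate (key‑step precursor)
16 | (4S,4aR,8aR)‑4,4a‑dimethyl‑3,4,4a,8a‑tetrahydronaphthalene‑2,7(1H,8H)‑dione (cis‑fused; C2, C8 ketones; C6=C7) | C1=C[C@@]2(C)[C@H](CC(=O)C[C@@H]2C)CC1=O | intermediate (key‑step product)
17 | C2 ethylene ketal (1,3‑dioxolane) of 16 | C1=C[C@@]2(C)[C@H](CC3(OCCO3)C[C@@H]2C)CC1=O | intermediate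
18 | sodium C8 dienolate of 17 (C8=C9, C6=C7) | C1=C[C@@]2(C)[C@H](CC3(OCCO3)C[C@@H]2C)C=C1[O-].[Na+] | intermediate (not isolated)
19 | 9β‑hydroxy derivative of 17 | C1=C[C@@]2(C)[C@H](CC3(OCCO3)C[C@@H]2C)[C@@H](O)C1=O | intermediate
20 | 9β‑(tert‑butyldimethylsilyloxy) derivative of 17 | C1=C[C@@]2(C)[C@H](CC3(OCCO3)C[C@@H]2C)[C@@H](O[Si](C)(C)C(C)(C)C)C1=O | intermediate
21 | 7‑iodo derivative of 20 | IC1=C[C@@]2(C)[C@H](CC3(OCCO3)C[C@@H]2C)[C@@H](O[Si](C)(C)C(C)(C)C)C1=O | intermediate
22 | 7‑(prop‑1‑en‑2‑yl) derivative of 20 | C=C(C)C1=C[C@@]2(C)[C@H](CC3(OCCO3)C[C@@H]2C)[C@@H](O[Si](C)(C)C(C)(C)C)C1=O | intermediate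
23 | (triphenylphosphine)copper C7=C8 dienolate from 22 | C=C(C)C=1C[C@@]2(C)[C@H](CC3(OCCO3)C[C@@H]2C)[C@@H](O[Si](C)(C)C(C)(C)C)C=1O[Cu-][P+](c1ccccc1)(c1ccccc1)c1ccccc1 | intermediate (not isolated)
24 | 7α‑isopropenyl‑8‑oxo‑9β‑silyloxy C2 ketal (C7 epimer of 25) | C=C(C)[C@@H]1C[C@@]2(C)[C@H](CC3(OCCO3)C[C@@H]2C)[C@@H](O[Si](C)(C)C(C)(C)C)C1=O | intermediate (not isolated)
25 | 7β‑isopropenyl‑8‑oxo‑9β‑silyloxy C2 ketal | C=C(C)[C@H]1C[C@@]2(C)[C@H](CC3(OCCO3)C[C@@H]2C)[C@@H](O[Si](C)(C)C(C)(C)C)C1=O | intermediate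
26 | 7β‑isopropenyl‑8α‑hydroxy‑9β‑silyloxy C2 ketal | C=C(C)[C@H]1C[C@@]2(C)[C@H](CC3(OCCO3)C[C@@H]2C)[C@@H](O[Si](C)(C)C(C)(C)C)[C@@H]1O | intermediate
27 | 8α‑acetoxy‑7β‑isopropenyl‑9β‑silyloxy C2 ketal | C=C(C)[C@H]1C[C@@]2(C)[C@H](CC3(OCCO3)C[C@@H]2C)[C@@H](O[Si](C)(C)C(C)(C)C)[C@@H]1OC(C)=O | intermediate
28 | 8α‑acetoxy‑9β‑hydroxy‑7β‑isopropenyl 2‑ketone | C=C(C)[C@H]1C[C@@]2(C)[C@H](CC(=O)C[C@@H]2C)[C@@H](O)[C@@H]1OC(C)=O | intermediate
29 | 8α‑acetoxy‑7β‑isopropenyl 2,9‑dione | C=C(C)[C@H]1C[C@@]2(C)[C@H](CC(=O)C[C@@H]2C)C(=O)[C@@H]1OC(C)=O | intermediate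
30 | C2 N,N‑dimethylhydrazone of 29 | C=C(C)[C@H]1C[C@@]2(C)[C@H](CC(=NN(C)C)C[C@@H]2C)C(=O)[C@@H]1OC(C)=O | intermediate
31 | 8α‑acetoxy‑9α‑hydroxy‑7β‑isopropenyl C2 N,N‑dimethylhydrazone | C=C(C)[C@H]1C[C@@]2(C)[C@H](CC(=NN(C)C)C[C@@H]2C)[C@H](O)[C@@H]1OC(C)=O | intermediate
32 | 3‑methylbut‑2‑enoic acid | CC(C)=CC(=O)O | starting material
33 | 3‑methylbut‑2‑enoic 2,4,6‑trichlorobenzoic anhydride | CC(C)=CC(=O)OC(=O)c1c(Cl)cc(Cl)cc1Cl | intermediate (not isolated)
34 | 8α‑acetoxy‑9α‑(3‑methylbut‑2‑enoyloxy)‑7β‑isopropenyl C2 N,N‑dimethylhydrazone | C=C(C)[C@H]1C[C@@]2(C)[C@H](CC(=NN(C)C)C[C@@H]2C)[C@H](OC(=O)C=C(C)C)[C@@H]1OC(C)=O | intermediate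
35 | (1S,2R,3R,4aR,5S,8aS)‑2‑acetoxy‑4a,5‑dimethyl‑7‑oxo‑3‑(prop‑1‑en‑2‑yl)decahydronaphthalen‑1‑yl 3‑methylbut‑2‑enoate | C=C(C)[C@H]1C[C@@]2(C)[C@H](CC(=O)C[C@@H]2C)[C@H](OC(=O)C=C(C)C)[C@@H]1OC(C)=O | target

**Totals**
Total step count: 22. Longest linear sequence: 22 steps (1 → 35); 2, 8 and 32 are commercial.

**Steps most likely to fail**

Step 8. The two enone arms may be discriminated poorly, because the C4 centre biases the closure only weakly, and the β‑branched methyl ketone may form its enamine slowly. Fallback: 15 is cyclised without a chiral catalyst (pyrrolidine/AcOH, or KOt‑Bu (cat.) in t‑BuOH). This should give both cis‑fused products, 16 and the 4,5‑trans‑dimethyl diastereomer F1, which are diastereomers and separable because C4 is already fixed. F1 is resubmitted to KOt‑Bu/t‑BuOH, where retro‑Michael opening to 15 and reclosure regenerate the mixture, and it is recycled. The fallback sets out from 15 and returns to the route at 16.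

Step 14. The isopropenyl double bond may migrate into conjugation with the C8 ketone during protonation or base equilibration, epimerisation at C7 may be incomplete, or 1,2‑reduction may compete. Fallback: the enone 20 is reduced conjugatively with LiBH(sBu)3 (THF, −78 °C) and the enolate is trapped with acetone. Carbon–carbon bond formation on the convex face should give the 7β‑(2‑hydroxypropan‑2‑yl) ketone F2 directly. NaBH4/CeCl3 then gives the 8α,11‑diol F3, and Ac2O/pyridine/DMAP acetylates only the secondary hydroxyl to give the monoacetate F4. Dehydration of the tertiary alcohol with Burgess reagent (toluene, 50 °C) should give the isopropenyl compound, to be separated from any isopropylidene isomer. No α‑isopropenyl ketone occurs on this path. It sets out from 20 and returns to the route at 27.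

Step 21. Acylation of the concave‑face axial hydroxyl may be slow, so that base‑mediated acetyl shift from O8 to O9 followed by acylation of the freed equatorial O8 gives the regioisomeric diester, or the senecioyl unit may deconjugate. Fallback: 31 is acylated with the smaller and more reactive (diethoxyphosphoryl)acetyl chloride (pyridine, CH2Cl2, −20 °C) to give the phosphonoacetate F5. The 3‑methylbut‑2‑enoate is then built on the molecule by Horner–Wadsworth–Emmons reaction with acetone (NaH, THF, 0 °C → rt). The fallback sets out from 31 and returns to the route at 34.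

**Further compounds**
F1 | step 8 | (4S,4aS,8aS)‑4,4a‑dimethyl‑3,4,4a,8a‑tetrahydronaphthalene‑2,7(1H,8H)‑dione (C5,C10 diastereomer of 16) | C1=C[C@]2(C)[C@@H](CC(=O)C[C@@H]2C)CC1=O
F2 | step 14 | 7β‑(2‑hydroxypropan‑2‑yl)‑8‑oxo‑9β‑(tert‑butyldimethylsilyloxy) C2 ketal | CC(C)(O)[C@H]1C[C@@]2(C)[C@H](CC3(OCCO3)C[C@@H]2C)[C@@H](O[Si](C)(C)C(C)(C)C)C1=O
F3 | step 14 | 7β‑(2‑hydroxypropan‑2‑yl)‑8α‑hydroxy‑9β‑(tert‑butyldimethylsilyloxy) C2 ketal | CC(C)(O)[C@H]1C[C@@]2(C)[C@H](CC3(OCCO3)C[C@@H]2C)[C@@H](O[Si](C)(C)C(C)(C)C)[C@@H]1O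
F4 | step 14 | 8α‑acetoxy‑7β‑(2‑hydroxypropan‑2‑yl)‑9β‑(tert‑butyldimethylsilyloxy) C2 ketal | CC(C)(O)[C@H]1C[C@@]2(C)[C@H](CC3(OCCO3)C[C@@H]2C)[C@@H](O[Si](C)(C)C(C)(C)C)[C@@H]1OC(C)=O
F5 | step 21 | 8α‑acetoxy‑9α‑[(diethoxyphosphoryl)acetoxy]‑7β‑isopropenyl C2 N,N‑dimethylhydrazone | C=C(C)[C@H]1C[C@@]2(C)[C@H](CC(=NN(C)C)C[C@@H]2C)[C@H](OC(=O)CP(=O)(OCC)OCC)[C@@H]1OC(C)=O
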